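**Plan**

1. Numbering: ring C1 (isopropenyl), C2, C3–C4 epoxide (methyl on C4), C5 (angelate), C6, C7–C8 epoxide (methyl on C8), C9 (OH), C10 (senecioate). The retrosynthesis first removes both esters and both epoxides (each from a Z ring alkene) and takes the C9/C10 oxygens back to a C9 ketone.
2. In the resulting (3Z,7Z)-cyclodecadien-9-one the C3=C4 alkene and the C9 carbonyl are 1,5-related through the C1–C2 bond and C1 bears the isopropenyl group: the retron of an oxy-Cope shift. Cutting C1–C2 and joining C4–C9 gives a cyclohex-2-en-1-ol (ring C4–C9, C7=C8 already present) with a vinyl arm on C4 and an (E)-3-methylbutadienyl arm on C9, cis to each other.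
3. Forward: the six-membered ring is bought as 2-methylcyclohex-2-enone. CBS reduction, directed epoxidation, oxidation, vinyl addition and a semipinacol vinyl shift build the C4 quaternary centre and the C5 oxygen. C8 methylation, dehydrogenation, enynyl addition and hydroalumination give the precursor. The ten-membered ring then arises in one step by four-carbon ring expansion, and the two epoxides are closed last (C3–C4, then C7–C8).
4. Stereochemistry: the absolute configuration comes from the CBS reduction and is relayed through the epoxide to C4 and C5. The C5 silyloxy group steers the C9 addition and selects the chair of the rearrangement, which fixes Z at C3=C4 and transfers chirality to C1.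
5. C5 and C10 are then adjusted by Mitsunobu inversions. The C3–C4 epoxide is set trans to O5 by hydroxyl-directed peracid epoxidation, C9 by chelation-controlled reduction, and the C7–C8 epoxide cis to O9 by vanadium-directed epoxidation.

Key step: step 11

Remark: C-numbers in the text always mean the ring numbering of the plan (the six-membered intermediates are ring C4–C9); the ten-membered compounds are named with this numbering, the six-membered ones with their own systematic locants.

**Route**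

Step 1
Reactants: 1 2-methylcyclohex-2-en-1-one
Product: 2 (S)-2-methylcyclohex-2-en-1-ol
Conditions: (R)-1-methyl-3,3-diphenyltetrahydro-1H,3H-pyrrolo[1,2-c][1,3,2]oxazaborole (the (R)-methyl-CBS catalyst, 10 mol %), BH3·SMe2, THF, −20 °C; MeOH, aq. work-up
Reagents that add atoms: none
Why: Corey–Bakshi–Shibata reduction, in which the ketone binds the catalyst with its 2-methylvinyl side as the large group so that hydride reaches one carbonyl face only, should give the S allylic alcohol, the source of all absolute configuration in the route.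

Step 2
Reactants: 2 (S)-2-methylcyclohex-2-en-1-ol
Product: 3 (1S,2S,6R)-1-methyl-7-oxabicyclo[4.1.0]heptan-2-ol
Conditions: VO(acac)2 (2 mol %), t-BuOOH, CH2Cl2, 0 °C → rt
Reagents that add atoms: tert-butyl hydroperoxide CC(C)(C)OO
Why: Vanadium-catalysed hydroxyl-directed epoxidation delivers oxygen from the metal-bound hydroxyl to the same face of the cyclohexene, so the epoxide (the future C4 and C5 centres) should form cis to the OH.

Step 3
Reactants: 3 (1S,2S,6R)-1-methyl-7-oxabicyclo[4.1.0]heptan-2-ol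
Product: 4 (1R,6R)-1-methyl-7-oxabicyclo[4.1.0]heptan-2-one
Conditions: Dess–Martin periodinane, CH2Cl2, rt
Reagents that add atoms: none
Why: Dess–Martin oxidation of the secondary alcohol under neutral conditions leaves the epoxide intact, and the epoxide now carries the stereochemical information.

Step 4
Reactants: 4 (1R,6R)-1-methyl-7-oxabicyclo[4.1.0]heptan-2-one
Product: 5 (1R,2R,6R)-2-ethenyl-1-methyl-7-oxabicyclo[4.1.0]heptan-2-ol
Conditions: CH2=CHMgBr, THF, −78 °C; then H2O
Reagents that add atoms: vinylmagnesium bromide C=C[Mg]Br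
Why: Grignard 1,2-addition to an alpha,beta-epoxy ketone takes place anti to the epoxide oxygen, which should give the tertiary C9 alcohol with OH cis and vinyl trans to the epoxide oxygen, the arrangement needed for migration.

Step 5
Reactants: 5 (1R,2R,6R)-2-ethenyl-1-methyl-7-oxabicyclo[4.1.0]heptan-2-ol
Product: 6 (2S,3R)-2-ethenyl-3-hydroxy-2-methylcyclohexan-1-one
Conditions: ZnBr2 (20 mol %), CH2Cl2, 0 °C → rt
Reagents that add atoms: none
Why: Semipinacol rearrangement of a 2,3-epoxy alcohol: ZnBr2 opens the epoxide at its tertiary carbon C4 and the vinyl group, antiperiplanar to the breaking C–O bond, shifts from C9 to C4 with inversion while C9 becomes the ketone, so the C4 quaternary centre forms stereospecifically with the C5 hydroxyl cis to methyl and trans to vinyl.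

Step 6
Reactants: 6 (2S,3R)-2-ethenyl-3-hydroxy-2-methylcyclohexan-1-one
Product: 7 (2S,3R)-3-[(tert-butyldimethylsilyl)oxy]-2-ethenyl-2-methylcyclohexan-1-one
Conditions: TBSOTf, 2,6-lutidine, CH2Cl2, −78 → 0 °C
Reagents that add atoms: tert-butyldimethylsilyl trifluoromethanesulfonate CC(C)(C)[Si](C)(C)OS(=O)(=O)C(F)(F)F
Why: Silylation with the silyl triflate and a hindered pyridine base protects the neopentyl-type secondary alcohol without exposing the beta-hydroxy ketone to retro-aldol cleavage.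

Step 7
Reactants: 7 (2S,3R)-3-[(tert-butyldimethylsilyl)oxy]-2-ethenyl-2-methylcyclohexan-1-one
Product: 9 (2S,3R,6RS)-3-[(tert-butyldimethylsilyl)oxy]-2-ethenyl-2,6-dimethylcyclohexan-1-one, via lithium enolate 8 (not isolated)
Conditions: LiN(iPr)2, THF, −78 °C; MeI, −78 → −20 °C
Reagents that add atoms: iodomethane CI
Why: Kinetic enolate alkylation can occur only at C8 because C4 is quaternary, and the C8 configuration is irrelevant because this centre becomes sp2 in step 8.

Step 8
Reactants: 9 (2S,3R,6RS)-3-[(tert-butyldimethylsilyl)oxy]-2-ethenyl-2,6-dimethylcyclohexan-1-one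
Product: 11 (5R,6S)-5-[(tert-butyldimethylsilyl)oxy]-6-ethenyl-2,6-dimethylcyclohex-2-en-1-one, via trimethylsilyl enol ether 10 (not isolated)
Conditions: TMSOTf, Et3N, CH2Cl2, 0 °C; crude enol ether, Pd(OAc)2 (1.1 equiv), MeCN, rt
Reagents that add atoms: none
Why: Saegusa–Ito dehydrogenation: the only possible silyl enol ether (C9=C8) is palladated by Pd(OAc)2 and beta-hydride elimination toward C7 gives the endocyclic 2-methyl enone, which fixes C7=C8 as a cis ring alkene before the ring expansion.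

Step 9
Reactants: 11 (5R,6S)-5-[(tert-butyldimethylsilyl)oxy]-6-ethenyl-2,6-dimethylcyclohex-2-en-1-one; 12 2-methylbut-1-en-3-yne
Product: 14 (1R,5R,6S)-5-[(tert-butyldimethylsilyl)oxy]-6-ethenyl-2,6-dimethyl-1-(3-methylbut-3-en-1-yn-1-yl)cyclohex-2-en-1-ol, via lithium acetylide 13 (not isolated)
Conditions: 12, n-BuLi, THF, −78 °C; then 11, −78 → −30 °C; H2O
Reagents that add atoms: none
Why: 1,2-Addition of a lithium acetylide to the enone: in the half-chair with the C5 silyloxy group equatorial the C4 methyl is pseudo-axial and blocks its face, whereas the other half-chair is shielded on both faces (axial silyloxy and axial vinyl), so the nucleophile should enter anti to the methyl and set C9 with the new arm cis to the vinyl group.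

Step 10
Reactants: 14 (1R,5R,6S)-5-[(tert-butyldimethylsilyl)oxy]-6-ethenyl-2,6-dimethyl-1-(3-methylbut-3-en-1-yn-1-yl)cyclohex-2-en-1-ol
Product: 15 (1S,5R,6S)-5-[(tert-butyldimethylsilyl)oxy]-6-ethenyl-2,6-dimethyl-1-[(1E)-3-methylbuta-1,3-dien-1-yl]cyclohex-2-en-1-ol
Conditions: NaAlH2(OCH2CH2OMe)2, THF, 0 °C → rt; aq. potassium sodium tartrate
Reagents that add atoms: none
Why: Alkoxide-directed trans-hydroalumination of the propargylic alcohol followed by protonolysis gives the E alkene of the dienyl arm and leaves the other alkenes and the silyl ether untouched.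

Step 11
Reactants: 15 (1S,5R,6S)-5-[(tert-butyldimethylsilyl)oxy]-6-ethenyl-2,6-dimethyl-1-[(1E)-3-methylbuta-1,3-dien-1-yl]cyclohex-2-en-1-ol
Product: 18 (1S,3Z,5R,7Z)-5-[(tert-butyldimethylsilyl)oxy]-4,8-dimethyl-1-(prop-1-en-2-yl)cyclodeca-3,7-dien-9-one, via potassium alkoxide 16 (not isolated), via potassium dienolate 17 (not isolated)
Conditions: KH (1.5 equiv), 18-crown-6 (1.5 equiv), THF, 0 °C → rt; then AcOH, −78 °C
Reagents that add atoms: none
Why: KH and 18-crown-6 give the free tertiary alkoxide 16, whose C4–C9 bond is weakened so that the 1,5-diene C1=C10–C9–C4–C3=C2 undergoes a concerted [3,3] shift that forms C1–C2 and the cross-conjugated dienolate 17, which acetic acid protonates at C10. The closest known reaction type is the anionic oxy-Cope ring expansion of 1,2-dialkenylcyclohexanols and of 6-alkenyl-1-alkenylcyclohex-2-enols to cyclodecenones. The ten-membered ring is not closed end to end but arises by four-carbon ring expansion: the two arms are joined through a six-membered chair transition state while the ring bond C4–C9 opens. The new C1 stereocentre is set by chirality transfer from C4 and C9, the E geometry of the dienyl arm placing the isopropenyl group pseudo-equatorial and the cis arms presenting one face of the diene terminus to the vinyl carbon. The step needs the chair with the C4 methyl pseudo-equatorial and C5 pseudo-axial (Z at C3=C4) over the alternative chair (E alkene, opposite C1); this is secured by the cis arms, by the methyl and by the equatorial C5 silyloxy group, which would be syn-axial to the alkoxide in the other half-chair. The ring C7=C8 bond is a spectator that stays Z and ends up conjugated with the C9 carbonyl.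

Step 12
Reactants: 18 (1S,3Z,5R,7Z)-5-[(tert-butyldimethylsilyl)oxy]-4,8-dimethyl-1-(prop-1-en-2-yl)cyclodeca-3,7-dien-9-one
Product: 19 (1S,3Z,5R,7Z)-5-hydroxy-4,8-dimethyl-1-(prop-1-en-2-yl)cyclodeca-3,7-dien-9-one
Conditions: HF·pyridine, pyridine, THF, 0 °C → rt
Reagents that add atoms: none
Why: Fluoride-mediated cleavage of the silyl ether under buffered conditions frees the allylic C5 alcohol without touching the enone or the diene.

Step 13
Reactants: 19 (1S,3Z,5R,7Z)-5-hydroxy-4,8-dimethyl-1-(prop-1-en-2-yl)cyclodeca-3,7-dien-9-one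
Product: 21 (1S,3Z,5S,7Z)-5-hydroxy-4,8-dimethyl-1-(prop-1-en-2-yl)cyclodeca-3,7-dien-9-one, via 4-nitrobenzoate ester 20 (not isolated)
Conditions: 4-O2NC6H4CO2H, PPh3, diisopropyl azodicarboxylate, THF, 0 °C → rt; then K2CO3 (cat.), MeOH, 0 °C
Reagents that add atoms: 4-nitrobenzoic acid OC(=O)c1ccc(cc1)[N+](=O)[O-]
Why: Mitsunobu reaction of a secondary allylic alcohol proceeds by SN2 displacement of the oxyphosphonium group by the carboxylate and so inverts C5 to the configuration of the target, and mild methanolysis of the activated ester then releases the alcohol.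

Step 14
Reactants: 21 (1S,3Z,5S,7Z)-5-hydroxy-4,8-dimethyl-1-(prop-1-en-2-yl)cyclodeca-3,7-dien-9-one
Product: 22 (1S,3S,4R,5S,7Z)-3,4-epoxy-5-hydroxy-4,8-dimethyl-1-(prop-1-en-2-yl)cyclodec-7-en-9-one
Conditions: mCPBA (1.05 equiv), CH2Cl2, −20 → 0 °C
Reagents that add atoms: 3-chloroperbenzoic acid OOC(=O)c1cccc(Cl)c1
Why: Hydroxyl-directed peracid (Henbest) epoxidation: with the ring carbon C2 cis on the alkene the hydrogen-bonded transition state should give the threo (ring-trans) epoxy alcohol, as with medium-ring Z-cycloalkenols, the trisubstituted allylic alkene reacting faster than the isopropenyl group and the enone alkene being inert, so C3 and C4 are set here.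

Step 15
Reactants: 22 (1S,3S,4R,5S,7Z)-3,4-epoxy-5-hydroxy-4,8-dimethyl-1-(prop-1-en-2-yl)cyclodec-7-en-9-one; 23 angelic acid
Product: 25 (1S,3S,4S,5S,7Z)-3,4-epoxy-4,8-dimethyl-9-oxo-1-(prop-1-en-2-yl)cyclodec-7-en-5-yl (2Z)-2-methylbut-2-enoate, via mixed anhydride 24 (not isolated)
Conditions: 23, 2,4,6-Cl3C6H2COCl, Et3N, toluene, rt; then 22, 75 °C
Reagents that add atoms: none
Why: Yamaguchi-type esterification through the mixed anhydride without a nucleophilic catalyst acylates the only free hydroxyl and avoids Z-to-E isomerisation of the angelate.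

Step 16
Reactants: 25 (1S,3S,4S,5S,7Z)-3,4-epoxy-4,8-dimethyl-9-oxo-1-(prop-1-en-2-yl)cyclodec-7-en-5-yl (2Z)-2-methylbut-2-enoate
Product: 27 (1R,3S,4S,5S,7Z,10R)-3,4-epoxy-10-hydroxy-4,8-dimethyl-9-oxo-1-(prop-1-en-2-yl)cyclodec-7-en-5-yl (2Z)-2-methylbut-2-enoate, via sodium enolate 26 (not isolated)
Conditions: NaN(SiMe3)2, THF, −78 °C; 2-(phenylsulfonyl)-3-phenyloxaziridine, −78 °C; AcOH
Reagents that add atoms: 2-(phenylsulfonyl)-3-phenyloxaziridine O=S(=O)(N1OC1c1ccccc1)c1ccccc1
Why: Kinetic alpha'-deprotonation of the enone at C10 (C8 carries no hydrogen) and Davis oxaziridine hydroxylation of the enolate; attack on the enolate face opposite to the C1–C2 ring bond is expected to give the 10R alcohol, epimeric with the target at C10 and therefore set up for inversion.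

Step 17
Reactants: 27 (1R,3S,4S,5S,7Z,10R)-3,4-epoxy-10-hydroxy-4,8-dimethyl-9-oxo-1-(prop-1-en-2-yl)cyclodec-7-en-5-yl (2Z)-2-methylbut-2-enoate; 28 3-methylbut-2-enoic acid
Product: 29 (1R,3S,4S,5S,7Z,10S)-3,4-epoxy-4,8-dimethyl-10-[(3-methylbut-2-enoyl)oxy]-9-oxo-1-(prop-1-en-2-yl)cyclodec-7-en-5-yl (2Z)-2-methylbut-2-enoate
Conditions: 28, PPh3, diisopropyl azodicarboxylate, toluene, 0 °C → rt
Reagents that add atoms: none
Why: Mitsunobu esterification, fast at a carbon alpha to a ketone, displaces the activated C10 oxygen by the senecioate with inversion and so installs the ester and the target C10 configuration in one operation.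

Step 18
Reactants: 29 (1R,3S,4S,5S,7Z,10S)-3,4-epoxy-4,8-dimethyl-10-[(3-methylbut-2-enoyl)oxy]-9-oxo-1-(prop-1-en-2-yl)cyclodec-7-en-5-yl (2Z)-2-methylbut-2-enoate
Product: 30 (1R,3S,4S,5S,7Z,9R,10S)-3,4-epoxy-9-hydroxy-4,8-dimethyl-10-[(3-methylbut-2-enoyl)oxy]-1-(prop-1-en-2-yl)cyclodec-7-en-5-yl (2Z)-2-methylbut-2-enoate
Conditions: Zn(BH4)2, Et2O, −20 °C; aq. work-up
Reagents that add atoms: none
Why: Zn(BH4)2 reduces enones at the carbonyl and, through a zinc chelate between the C9 carbonyl and the C10 ester oxygen (Cram chelate model), delivers hydride anti to the C10 substituent, which should give the 9,10-anti (ring-cis) hydroxy ester without touching the esters or the epoxide.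

Step 19
Reactants: 30 (1R,3S,4S,5S,7Z,9R,10S)-3,4-epoxy-9-hydroxy-4,8-dimethyl-10-[(3-methylbut-2-enoyl)oxy]-1-(prop-1-en-2-yl)cyclodec-7-en-5-yl (2Z)-2-methylbut-2-enoate
Product: 31 (1R,3S,4S,5S,7R,8S,9S,10S)-3,4:7,8-diepoxy-9-hydroxy-4,8-dimethyl-10-[(3-methylbut-2-enoyl)oxy]-1-(prop-1-en-2-yl)cyclodecan-5-yl (2Z)-2-methylbut-2-enoate (CNP0320216.1)
Conditions: VO(acac)2 (5 mol %), t-BuOOH, CH2Cl2, 0 °C
Reagents that add atoms: tert-butyl hydroperoxide CC(C)(C)OO
Why: Vanadium-catalysed hydroxyl-directed epoxidation is specific for the alkene of the allylic alcohol and, with the methyl on C8 (allylic 1,2-strain) and by analogy with medium-ring cycloalkenols, should deliver oxygen cis (erythro) to the C9 hydroxyl, setting C7 and C8 and completing the target.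

**Compound list**

1 | 2-methylcyclohex-2-en-1-one | CC1=CCCCC1=O | starting material
2 | (S)-2-methylcyclohex-2-en-1-ol | CC1=CCCC[C@@H]1O | intermediate
3 | (1S,2S,6R)-1-methyl-7-oxabicyclo[4.1.0]heptan-2-ol (epoxide cis to OH) | O[C@H]1CCC[C@H]2O[C@@]12C | intermediate
4 | (1R,6R)-1-methyl-7-oxabicyclo[4.1.0]heptan-2-one | O=C1CCC[C@H]2O[C@@]12C | intermediate
5 | (1R,2R,6R)-2-ethenyl-1-methyl-7-oxabicyclo[4.1.0]heptan-2-ol (OH cis to epoxide oxygen) | C=C[C@]1(O)CCC[C@H]2O[C@@]12C | intermediate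
6 | (2S,3R)-2-ethenyl-3-hydroxy-2-methylcyclohexan-1-one (OH cis to methyl) | O=C1CCC[C@@H](O)[C@]1(C)C=C | intermediate
7 | (2S,3R)-3-[(tert-butyldimethylsilyl)oxy]-2-ethenyl-2-methylcyclohexan-1-one | O=C1CCC[C@@H](O[Si](C)(C)C(C)(C)C)[C@]1(C)C=C | intermediate
8 | lithium enolate of 7 (C9=C8) | [Li+].[O-]C1=CCC[C@@H](O[Si](C)(C)C(C)(C)C)[C@]1(C)C=C | intermediate
9 | (2S,3R,6RS)-3-[(tert-butyldimethylsilyl)oxy]-2-ethenyl-2,6-dimethylcyclohexan-1-one (C8 epimers) | O=C1C(C)CC[C@@H](O[Si](C)(C)C(C)(C)C)[C@]1(C)C=C | intermediate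
10 | trimethylsilyl enol ether of 9 | C[Si](C)(C)OC1=C(C)CC[C@@H](O[Si](C)(C)C(C)(C)C)[C@]1(C)C=C | intermediate
11 | (5R,6S)-5-[(tert-butyldimethylsilyl)oxy]-6-ethenyl-2,6-dimethylcyclohex-2-en-1-one | O=C1C(C)=CC[C@@H](O[Si](C)(C)C(C)(C)C)[C@]1(C)C=C | intermediate
12 | 2-methylbut-1-en-3-yne | C=C(C)C#C | starting material
13 | lithium 3-methylbut-3-en-1-yn-1-ide | [Li+].[C-]#CC(C)=C | intermediate
14 | (1R,5R,6S)-5-[(tert-butyldimethylsilyl)oxy]-6-ethenyl-2,6-dimethyl-1-(3-methylbut-3-en-1-yn-1-yl)cyclohex-2-en-1-ol | C=C(C)C#C[C@]1(O)C(C)=CC[C@@H](O[Si](C)(C)C(C)(C)C)[C@]1(C)C=C | intermediate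
15 | (1S,5R,6S)-5-[(tert-butyldimethylsilyl)oxy]-6-ethenyl-2,6-dimethyl-1-[(1E)-3-methylbuta-1,3-dien-1-yl]cyclohex-2-en-1-ol | C=C(C)/C=C/[C@]1(O)C(C)=CC[C@@H](O[Si](C)(C)C(C)(C)C)[C@]1(C)C=C | intermediate
16 | potassium alkoxide of 15 | [K+].C=C(C)/C=C/[C@]1([O-])C(C)=CC[C@@H](O[Si](C)(C)C(C)(C)C)[C@]1(C)C=C | intermediate
17 | potassium dienolate of 18 (C9=C10 enolate, C8 and C1 trans) | [K+].C1/C=C(C)\C([O-])=C\[C@@H](C(C)=C)C/C=C(C)\[C@@H]1O[Si](C)(C)C(C)(C)C | intermediate
18 | (1S,3Z,5R,7Z)-5-[(tert-butyldimethylsilyl)oxy]-4,8-dimethyl-1-(prop-1-en-2-yl)cyclodeca-3,7-dien-9-one | C=C(C)[C@H]1C/C=C(C)\[C@H](O[Si](C)(C)C(C)(C)C)C/C=C(C)\C(=O)C1 | intermediate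
19 | (1S,3Z,5R,7Z)-5-hydroxy-4,8-dimethyl-1-(prop-1-en-2-yl)cyclodeca-3,7-dien-9-one | C=C(C)[C@H]1C/C=C(C)\[C@H](O)C/C=C(C)\C(=O)C1 | intermediate
20 | (1S,3Z,5S,7Z)-4,8-dimethyl-9-oxo-1-(prop-1-en-2-yl)cyclodeca-3,7-dien-5-yl 4-nitrobenzoate | C=C(C)[C@H]1C/C=C(C)\[C@@H](OC(=O)c2ccc(cc2)[N+](=O)[O-])C/C=C(C)\C(=O)C1 | intermediate
21 | (1S,3Z,5S,7Z)-5-hydroxy-4,8-dimethyl-1-(prop-1-en-2-yl)cyclodeca-3,7-dien-9-one | C=C(C)[C@H]1C/C=C(C)\[C@@H](O)C/C=C(C)\C(=O)C1 | intermediate
22 | (1S,3S,4R,5S,7Z)-3,4-epoxy-5-hydroxy-4,8-dimethyl-1-(prop-1-en-2-yl)cyclodec-7-en-9-one | C=C(C)[C@H]1C[C@@H]2O[C@]2(C)[C@@H](O)C/C=C(C)\C(=O)C1 | intermediate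
23 | angelic acid, (2Z)-2-methylbut-2-enoic acid | C/C=C(/C)C(=O)O | starting material
24 | (2Z)-2-methylbut-2-enoic 2,4,6-trichlorobenzoic anhydride | C/C=C(/C)C(=O)OC(=O)c1c(Cl)cc(Cl)cc1Cl | intermediate
25 | (1S,3S,4S,5S,7Z)-3,4-epoxy-4,8-dimethyl-9-oxo-1-(prop-1-en-2-yl)cyclodec-7-en-5-yl (2Z)-2-methylbut-2-enoate | C=C(C)[C@H]1C[C@@H]2O[C@]2(C)[C@@H](OC(=O)/C(C)=C\C)C/C=C(C)\C(=O)C1 | intermediate
26 | sodium enolate of 25 (C9=C10) | [Na+].C=C(C)[C@H]1C[C@@H]2O[C@]2(C)[C@@H](OC(=O)/C(C)=C\C)C/C=C(C)\C([O-])=C1 | intermediate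
27 | (1R,3S,4S,5S,7Z,10R)-3,4-epoxy-10-hydroxy-4,8-dimethyl-9-oxo-1-(prop-1-en-2-yl)cyclodec-7-en-5-yl (2Z)-2-methylbut-2-enoate | C=C(C)[C@H]1C[C@@H]2O[C@]2(C)[C@@H](OC(=O)/C(C)=C\C)C/C=C(C)\C(=O)[C@@H]1O | intermediate
28 | 3-methylbut-2-enoic acid (senecioic acid) | CC(C)=CC(=O)O | starting material
29 | (1R,3S,4S,5S,7Z,10S)-3,4-epoxy-4,8-dimethyl-10-[(3-methylbut-2-enoyl)oxy]-9-oxo-1-(prop-1-en-2-yl)cyclodec-7-en-5-yl (2Z)-2-methylbut-2-enoate | C=C(C)[C@H]1C[C@@H]2O[C@]2(C)[C@@H](OC(=O)/C(C)=C\C)C/C=C(C)\C(=O)[C@H]1OC(=O)C=C(C)C | intermediate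
30 | (1R,3S,4S,5S,7Z,9R,10S)-3,4-epoxy-9-hydroxy-4,8-dimethyl-10-[(3-methylbut-2-enoyl)oxy]-1-(prop-1-en-2-yl)cyclodec-7-en-5-yl (2Z)-2-methylbut-2-enoate | C=C(C)[C@H]1C[C@@H]2O[C@]2(C)[C@@H](OC(=O)/C(C)=C\C)C/C=C(C)\[C@@H](O)[C@H]1OC(=O)C=C(C)C | intermediate
31 | (1R,3S,4S,5S,7R,8S,9S,10S)-3,4:7,8-diepoxy-9-hydroxy-4,8-dimethyl-10-[(3-methylbut-2-enoyl)oxy]-1-(prop-1-en-2-yl)cyclodecan-5-yl (2Z)-2-methylbut-2-enoate | C=C(C)[C@H]1C[C@@H]2O[C@]2(C)[C@@H](OC(=O)/C(C)=C\C)C[C@H]2O[C@@]2(C)[C@@H](O)[C@H]1OC(=O)C=C(C)C | target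

**Count and risks**

Total step count: 19. Longest linear sequence: 19 steps (1 → 31); compounds 12, 23 and 28 are bought and used directly.

Steps most likely to fail:

Step 17. The Mitsunobu displacement at the hindered alpha-ketol carbon may be diverted into elimination toward C1 or into loss of configuration by enolisation. It also depends on the hydroxylation of step 16 having placed oxygen on the expected enolate face. The fallback sets out from 25. The sodium enolate is brominated with N-bromosuccinimide at −78 °C to give the 10-bromo ketone F1, with bromine on the same exposed face. Caesium 3-methylbut-2-enoate (from 28 and Cs2CO3) in DMF then displaces bromide with inversion, an SN2 substitution of an alpha-halo ketone by a carboxylate, and the route is rejoined at 29.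

Step 11. The rearrangement may pass through the other chair (E alkene at C3=C4 and the epimer at C1). The silyl group may migrate from O5 to the C9 alkoxide and stall the reaction, or the alkoxide may fragment. The fallback sets out from 15. The tertiary alcohol is silylated with N-(trimethylsilyl)imidazole to the trimethylsilyl ether F2. This is heated in degassed decalin at about 200 °C in a sealed tube, a neutral silyloxy-Cope rearrangement through the same chair, to give the silyl dienol ether F3. K2CO3 in MeOH cleaves the enol ether only and the route is rejoined at 18.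

Step 14. The peracid may attack the isopropenyl group competitively or deliver oxygen to the wrong alkene face, and the acid formed may open the new epoxide transannularly. The fallback sets out from 19, before the inversion. VO(acac)2 and t-BuOOH epoxidise only the alkene of the allylic alcohol, cis to the C5 hydroxyl, which is already the face required in the target, and give the epoxy alcohol F4. Mitsunobu inversion with 4-nitrobenzoic acid gives the ester F5, and methanolysis with K2CO3 rejoins the route at 22.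

Further compounds
F1 | step 17 | (1R,3S,4S,5S,7Z,10R)-10-bromo-3,4-epoxy-4,8-dimethyl-9-oxo-1-(prop-1-en-2-yl)cyclodec-7-en-5-yl (2Z)-2-methylbut-2-enoate | C=C(C)[C@H]1C[C@@H]2O[C@]2(C)[C@@H](OC(=O)/C(C)=C\C)C/C=C(C)\C(=O)[C@@H]1Br
F2 | step 11 | trimethylsilyl ether of 15 | C=C(C)/C=C/[C@]1(O[Si](C)(C)C)C(C)=CC[C@@H](O[Si](C)(C)C(C)(C)C)[C@]1(C)C=C
F3 | step 11 | C9 trimethylsilyl dienol ether of 18 (C9=C10, C8 and C1 trans) | C1/C=C(C)\C(O[Si](C)(C)C)=C\[C@@H](C(C)=C)C/C=C(C)\[C@@H]1O[Si](C)(C)C(C)(C)C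
F4 | step 14 | (1S,3S,4R,5R,7Z)-3,4-epoxy-5-hydroxy-4,8-dimethyl-1-(prop-1-en-2-yl)cyclodec-7-en-9-one | C=C(C)[C@H]1C[C@@H]2O[C@]2(C)[C@H](O)C/C=C(C)\C(=O)C1
F5 | step 14 | (1S,3S,4S,5S,7Z)-3,4-epoxy-4,8-dimethyl-9-oxo-1-(prop-1-en-2-yl)cyclodec-7-en-5-yl 4-nitrobenzoate | C=C(C)[C@H]1C[C@@H]2O[C@]2(C)[C@@H](OC(=O)c3ccc(cc3)[N+](=O)[O-])C/C=C(C)\C(=O)C1
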